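## Retrosynthetic overview
1. Chain numbering runs from C1 (lactone C=O) to C15 (CH2 on the furan). The γ-lactone is opened to a C4-hydroxy enoate (conjugate reduction, then lactonisation), and C1–C2 come from a Wittig reaction on a C3 aldehyde.
2. The key disconnection is C4–C5. The lithium enolate of the (S)-lactic acid/pivalaldehyde dioxolanone (fragment C: C3, C4, 4-Me) adds in an aldol reaction to the C5–C15 aldehyde, setting C4 (S) and C5 (R).
3. The C5–C15 aldehyde is cut at C10–C11. A C5–C10 alkynediol (fragment B) couples with a furyl allylic bromide (fragment A), and trans-hydroalumination then gives the 9E alkene.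
4. Fragment B comes from geraniol: Sharpless epoxidation sets C8, the epoxy chloride gives the alkynol, and ozonolysis trims the chain. Fragment A comes from furan-3-carbaldehyde by two Wittig olefinations (12E).
5. Ring order: the furan is bought, the oxirane (step 7) and the dioxolanone (step 16) are temporary, and the γ-lactone is closed last (step 22).

Assumption: the target SMILES is read as (4S,5R,8S,9E,12E), that is (5S)-5-[(1R,4S,5E,8E)-11-(furan-3-yl)-1,4-dihydroxy-4,8-dimethylundeca-5,8-dien-1-yl]-5-methyloxolan-2-one. LiN(i-Pr)2 is used as the commercial solution.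

## Route

Step 1
Reactants: 1 furan-3-carbaldehyde; 2 ethyl (triphenylphosphoranylidene)acetate
Product: 3 ethyl (E)-3-(furan-3-yl)prop-2-enoate
Conditions: CH2Cl2, rt, 12 h
Reagents that add atoms: none
Why: Wittig olefination with a stabilised ylide needs no base and is clean on this non-enolisable aldehyde, and the E/Z ratio does not matter because the alkene is saturated next.

Step 2
Reactants: 3 ethyl (E)-3-(furan-3-yl)prop-2-enoate
Product: 4 ethyl 3-(furan-3-yl)propanoate
Conditions: H2 (1 atm), 10 % Pd/C, EtOAc, rt, stopped after 1 equiv H2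
Reagents that add atoms: none
Why: Catalytic hydrogenation takes the unhindered conjugated C=C much faster than the aromatic furan, so stopping at one equivalent of H2 gives the saturated ester.

Step 3
Reactants: 4 ethyl 3-(furan-3-yl)propanoate
Product: 5 3-(furan-3-yl)propanal
Conditions: i-Bu2AlH (1.05 equiv), CH2Cl2, −78 °C; MeOH, then aq. potassium sodium tartrate
Reagents that add atoms: none
Why: In this partial ester reduction the tetrahedral aluminium hemiacetal is stable at −78 °C and releases the aldehyde only on quenching.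

Step 4
Reactants: 5 3-(furan-3-yl)propanal; 6 ethyl 2-(triphenylphosphoranylidene)propanoate
Product: 7 ethyl (E)-5-(furan-3-yl)-2-methylpent-2-enoate
Conditions: CH2Cl2, rt, 16 h
Reagents that add atoms: none
Why: Wittig olefination with the α-methyl stabilised ylide gives the E-trisubstituted enoate (E:Z ≥ 95:5), which fixes the 12E geometry.

Step 5
Reactants: 7 ethyl (E)-5-(furan-3-yl)-2-methylpent-2-enoate
Product: 8 (E)-5-(furan-3-yl)-2-methylpent-2-en-1-ol
Conditions: i-Bu2AlH (2.3 equiv), CH2Cl2, −78 → 0 °C; aq. potassium sodium tartrate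
Reagents that add atoms: none
Why: 1,2-Reduction of the enoate with i-Bu2AlH gives the allylic alcohol without touching the alkene geometry or the furan.

Step 6
Reactants: 8 (E)-5-(furan-3-yl)-2-methylpent-2-en-1-ol
Product: 10 3-[(3E)-5-bromo-4-methylpent-3-en-1-yl]furan, via allylic mesylate 9 (not isolated)
Conditions: MsCl, Et3N, THF, −40 °C; then LiBr (4 equiv), THF, 0 °C
Reagents that add atoms: methanesulfonyl chloride, CS(=O)(=O)Cl (mesyl group of 9 only); lithium bromide, [Li+].[Br-]
Why: Mesylation followed by SN2 displacement with bromide is non-acidic, so there is no allylic transposition, no E/Z loss and no furan damage.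

Step 7
Reactants: 11 geraniol
Product: 12 [(2S,3S)-3-methyl-3-(4-methylpent-3-en-1-yl)oxiran-2-yl]methanol
Conditions: Ti(OiPr)4 (5 mol %), L-(+)-diethyl tartrate (7 mol %), t-BuOOH (2 equiv), 4 Å MS, CH2Cl2, −20 °C
Reagents that add atoms: tert-butyl hydroperoxide, CC(C)(C)OO
Why: Sharpless asymmetric epoxidation is directed by the allylic OH, so only the 2,3-alkene reacts, and L-(+)-tartrate gives the (2S,3S)-epoxide (about 95 % ee), which sets the future C8.

Step 8
Reactants: 12 [(2S,3S)-3-methyl-3-(4-methylpent-3-en-1-yl)oxiran-2-yl]methanol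
Product: 13 (2S,3R)-3-(chloromethyl)-2-methyl-2-(4-methylpent-3-en-1-yl)oxirane
Conditions: PPh3, CCl4, NaHCO3 (cat.), reflux, 3 h
Reagents that add atoms: tetrachloromethane, ClC(Cl)(Cl)Cl
Why: Appel chlorination replaces the primary OH by SN2 under near-neutral conditions and leaves both oxirane centres spatially unchanged (only the descriptor of the CH carbon changes).

Step 9
Reactants: 13 (2S,3R)-3-(chloromethyl)-2-methyl-2-(4-methylpent-3-en-1-yl)oxirane
Product: 15 (3S)-3,7-dimethyloct-6-en-1-yn-3-ol, via chlorovinyl lithium alkoxide 14 (not isolated)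
Conditions: n-BuLi (3.5 equiv), THF, −78 → −30 °C; H2O
Reagents that add atoms: n-butyllithium, [Li]CCCC (lithium of 14 only)
Why: In this base-induced double elimination (Takano–Yadav alkynol synthesis), deprotonation next to chlorine opens the oxirane at the CH carbon and loss of HCl gives the alkyne, while the C–O bond at the quaternary carbon is never broken, so C8 stays S.

Step 10
Reactants: 15 (3S)-3,7-dimethyloct-6-en-1-yn-3-ol
Product: 17 (4S)-4-methylhex-5-yne-1,4-diol, via hydroxy aldehyde 16 (not isolated)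
Conditions: O3, CH2Cl2–MeOH (4:1), Sudan Red 7B, −78 °C; then NaBH4, −78 °C → rt
Reagents that add atoms: ozone, [O-][O+]=O
Why: In this ozonolysis with reductive work-up the electron-rich trisubstituted alkene reacts orders of magnitude faster than the terminal alkyne (dye end-point), and NaBH4 reduces the aldehyde/lactol to the diol.

Step 11
Reactants: 10 3-[(3E)-5-bromo-4-methylpent-3-en-1-yl]furan; 17 (4S)-4-methylhex-5-yne-1,4-diol
Product: 18 (4S,8E)-11-(furan-3-yl)-4,8-dimethylundec-8-en-5-yne-1,4-diol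
Conditions: CuI (10 mol %), K2CO3 (1.5 equiv), n-Bu4NBr, DMF, rt, 16 h
Reagents that add atoms: none
Why: Copper-catalysed allylic substitution by a terminal alkyne (Jeffery conditions) tolerates free hydroxyls and attacks the primary allylic carbon, forming C10–C11 with the 12E alkene retained.

Step 12
Reactants: 18 (4S,8E)-11-(furan-3-yl)-4,8-dimethylundec-8-en-5-yne-1,4-diol
Product: 19 (4S,5E,8E)-11-(furan-3-yl)-4,8-dimethylundeca-5,8-diene-1,4-diol
Conditions: NaAlH2(OCH2CH2OMe)2 (5 equiv), THF, 0 °C → rt; aq. potassium sodium tartrate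
Reagents that add atoms: none
Why: In this directed hydroalumination the propargylic aluminium alkoxide delivers hydride intramolecularly, and trans-addition followed by protonolysis gives only the E-alkene, while the isolated alkene and the furan are inert.

Step 13
Reactants: 19 (4S,5E,8E)-11-(furan-3-yl)-4,8-dimethylundeca-5,8-diene-1,4-diol
Product: 20 3-[(3E,6E,8S)-4,8-dimethyl-8,11-bis(triethylsilyloxy)undeca-3,6-dien-1-yl]furan
Conditions: Et3SiOTf (2.6 equiv), 2,6-lutidine (4 equiv), CH2Cl2, −78 → 0 °C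
Reagents that add atoms: triethylsilyl trifluoromethanesulfonate, CC[Si](CC)(CC)OS(=O)(=O)C(F)(F)F
Why: Silylation with a silyl triflate and a hindered base caps even the tertiary allylic alcohol at low temperature without ionising it.

Step 14
Reactants: 20 3-[(3E,6E,8S)-4,8-dimethyl-8,11-bis(triethylsilyloxy)undeca-3,6-dien-1-yl]furan
Product: 21 (4S,5E,8E)-11-(furan-3-yl)-4,8-dimethyl-4-(triethylsilyloxy)undeca-5,8-dien-1-ol
Conditions: pyridinium p-toluenesulfonate (10 mol %), MeOH–CH2Cl2 (1:3), −10 → 0 °C, TLC control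
Reagents that add atoms: none
Why: Acid-catalysed methanolysis of silyl ethers is governed by sterics, so the primary triethylsilyl ether is cleaved far faster than the tertiary one.

Step 15
Reactants: 21 (4S,5E,8E)-11-(furan-3-yl)-4,8-dimethyl-4-(triethylsilyloxy)undeca-5,8-dien-1-ol
Product: 22 (4S,5E,8E)-11-(furan-3-yl)-4,8-dimethyl-4-(triethylsilyloxy)undeca-5,8-dienal
Conditions: (COCl)2, DMSO, CH2Cl2, −78 °C; Et3N, → 0 °C
Reagents that add atoms: none
Why: Swern oxidation stops at the aldehyde and is tolerated by the furan, the skipped diene and the tertiary silyl ether.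

Step 16
Reactants: 23 (S)-lactic acid; 24 pivalaldehyde
Product: 25 (2S,5S)-2-tert-butyl-5-methyl-1,3-dioxolan-4-one (cis)
Conditions: p-TsOH·H2O (cat.), H2SO4 (cat.), pentane, reflux, Dean–Stark; recrystallisation from pentane–Et2O, −78 °C
Reagents that add atoms: none
Why: Acid-catalysed acetalisation under thermodynamic control favours the cis acetal (about 4:1, purified by cold crystallisation), and the new 2S acetal centre stores the chirality of lactic acid (self-regeneration of stereocentres).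

Step 17
Reactants: 25 (2S,5S)-2-tert-butyl-5-methyl-1,3-dioxolan-4-one; 22 (4S,5E,8E)-11-(furan-3-yl)-4,8-dimethyl-4-(triethylsilyloxy)undeca-5,8-dienal
Product: 27 (2S,5R)-2-tert-butyl-5-[(1R,4S,5E,8E)-11-(furan-3-yl)-1-hydroxy-4,8-dimethyl-4-(triethylsilyloxy)undeca-5,8-dien-1-yl]-5-methyl-1,3-dioxolan-4-one, via lithium enolate 26 (not isolated)
Conditions: 25 (1.4 equiv), LiN(i-Pr)2 (1.45 equiv), THF, −78 °C, 30 min; 22 (1.0 equiv), −78 °C, 1 h; AcOH, −78 °C
Reagents that add atoms: lithium diisopropylamide, [Li+].CC(C)[N-]C(C)C (lithium of 26 only)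
Why: In this intermolecular aldol addition the aldehyde attacks enolate 26 anti to the tert-butyl group (C4, > 20:1), and the ring-locked enolate (methyl cis to OLi) in a Zimmerman–Traxler chair with the aldehyde chain equatorial places O4 and O5 anti, giving the 5R carbinol as the major epimer (expected about 4–6:1, separated on silica).

Step 18
Reactants: 27 aldol adduct
Product: 28 (2S,5R)-2-tert-butyl-5-[(1R,4S,5E,8E)-1-(tert-butyldimethylsilyloxy)-11-(furan-3-yl)-4,8-dimethyl-4-(triethylsilyloxy)undeca-5,8-dien-1-yl]-5-methyl-1,3-dioxolan-4-one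
Conditions: t-BuMe2SiOTf (1.5 equiv), 2,6-lutidine, CH2Cl2, 0 °C
Reagents that add atoms: tert-butyldimethylsilyl trifluoromethanesulfonate, CC(C)(C)[Si](C)(C)OS(=O)(=O)C(F)(F)F
Why: Triflate-mediated silylation caps the hindered C5 carbinol, blocks retro-aldol cleavage, and provides a group robust enough not to migrate in the next steps.

Step 19
Reactants: 28 silylated aldol adduct
Product: 29 (2S,3R,6S,7E,10E)-3-(tert-butyldimethylsilyloxy)-13-(furan-3-yl)-2,6,10-trimethyl-6-(triethylsilyloxy)trideca-7,10-diene-1,2-diol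
Conditions: LiAlH4 (2 equiv), Et2O, 0 °C; H2O work-up
Reagents that add atoms: none
Why: Hydride reduction of the dioxolanone frees the C3 primary and C4 tertiary alcohols and removes the auxiliary aldehyde as neopentyl alcohol without touching any stereocentre.

Step 20
Reactants: 29 diol
Product: 30 (2R,3R,6S,7E,10E)-3-(tert-butyldimethylsilyloxy)-13-(furan-3-yl)-2-hydroxy-2,6,10-trimethyl-6-(triethylsilyloxy)trideca-7,10-dienal
Conditions: (COCl)2, DMSO, CH2Cl2, −78 °C; Et3N, → −20 °C; used crude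
Reagents that add atoms: none
Why: Swern oxidation acts only on the primary alcohol because the tertiary one has no carbinol hydrogen, and the aldehyde has no α-hydrogen, so C4 cannot epimerise (only its descriptor changes).

Step 21
Reactants: 30 hydroxy aldehyde; 31 methyl (triphenylphosphoranylidene)acetate
Product: 32 methyl (2E,4S,5R,8S,9E,12E)-5-(tert-butyldimethylsilyloxy)-15-(furan-3-yl)-4-hydroxy-4,8,12-trimethyl-8-(triethylsilyloxy)pentadeca-2,9,12-trienoate
Conditions: CH2Cl2, rt → 40 °C, 24 h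
Reagents that add atoms: none
Why: Wittig olefination under neutral conditions adds C1–C2 to the activated α-oxygenated aldehyde without base-induced ketol shift, and the new alkene geometry does not matter because it is reduced next.

Step 22
Reactants: 32 hydroxy enoate
Product: 34 (5S)-5-[(1R,4S,5E,8E)-1-(tert-butyldimethylsilyloxy)-11-(furan-3-yl)-4,8-dimethyl-4-(triethylsilyloxy)undeca-5,8-dien-1-yl]-5-methyloxolan-2-one, via saturated hydroxy ester 33 (not isolated)
Conditions: Cu(OAc)2·H2O (5 mol %), 1,2-bis(diphenylphosphino)benzene (5 mol %), (EtO)2MeSiH (3 equiv), t-BuOH (3 equiv), toluene, rt; then pyridinium p-toluenesulfonate (10 mol %), 4 Å MS, toluene, 45 °C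
Reagents that add atoms: none
Why: Copper hydride conjugate reduction touches only the electron-poor C2=C3 bond (isolated alkenes and furan are inert, and hydride delivery to C3 avoids γ-elimination), and the C4 tertiary OH then closes the five-membered lactone by transesterification while O5 is still silylated.

Step 23
Reactants: 34 bis-silylated lactone
Product: 35 (5S)-5-[(1R,4S,5E,8E)-11-(furan-3-yl)-1,4-dihydroxy-4,8-dimethylundeca-5,8-dien-1-yl]-5-methyloxolan-2-one (target)
Conditions: HF·pyridine, pyridine, THF, 0 °C → rt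
Reagents that add atoms: none
Why: Fluoride-driven desilylation under pyridine-buffered conditions frees both alcohols without ionising the tertiary allylic alcohol, opening the lactone or harming the furan.

## Compound list
1 | furan-3-carbaldehyde | O=Cc1ccoc1 | starting material
2 | ethyl (triphenylphosphoranylidene)acetate | CCOC(=O)C=P(c1ccccc1)(c1ccccc1)c1ccccc1 | starting material
3 | ethyl (E)-3-(furan-3-yl)prop-2-enoate | CCOC(=O)/C=C/c1ccoc1 | intermediate
4 | ethyl 3-(furan-3-yl)propanoate | CCOC(=O)CCc1ccoc1 | intermediate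
5 | 3-(furan-3-yl)propanal | O=CCCc1ccoc1 | intermediate
6 | ethyl 2-(triphenylphosphoranylidene)propanoate | CCOC(=O)C(C)=P(c1ccccc1)(c1ccccc1)c1ccccc1 | starting material
7 | ethyl (E)-5-(furan-3-yl)-2-methylpent-2-enoate | CCOC(=O)/C(C)=C/CCc1ccoc1 | intermediate
8 | (E)-5-(furan-3-yl)-2-methylpent-2-en-1-ol | OC/C(C)=C/CCc1ccoc1 | intermediate
9 | (E)-5-(furan-3-yl)-2-methylpent-2-en-1-yl methanesulfonate (not isolated) | CS(=O)(=O)OC/C(C)=C/CCc1ccoc1 | intermediate
10 | 3-[(3E)-5-bromo-4-methylpent-3-en-1-yl]furan | BrC/C(C)=C/CCc1ccoc1 | intermediate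
11 | geraniol | CC(C)=CCC/C(C)=C/CO | starting material
12 | [(2S,3S)-3-methyl-3-(4-methylpent-3-en-1-yl)oxiran-2-yl]methanol | CC(C)=CCC[C@]1(C)O[C@H]1CO | intermediate
13 | (2S,3R)-3-(chloromethyl)-2-methyl-2-(4-methylpent-3-en-1-yl)oxirane | CC(C)=CCC[C@]1(C)O[C@H]1CCl | intermediate
14 | lithium (3S)-1-chloro-3,7-dimethylocta-1,6-dien-3-olate, E/Z not defined (not isolated) | ClC=C[C@@](C)([O-])CCC=C(C)C.[Li+] | intermediate
15 | (3S)-3,7-dimethyloct-6-en-1-yn-3-ol | C#C[C@@](C)(O)CCC=C(C)C | intermediate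
16 | (4S)-4-hydroxy-4-methylhex-5-ynal, in equilibrium with its lactol (not isolated) | C#C[C@@](C)(O)CCC=O | intermediate
17 | (4S)-4-methylhex-5-yne-1,4-diol | C#C[C@@](C)(O)CCCO | intermediate
18 | (4S,8E)-11-(furan-3-yl)-4,8-dimethylundec-8-en-5-yne-1,4-diol | C/C(=C\CCc1ccoc1)CC#C[C@@](C)(O)CCCO | intermediate
19 | (4S,5E,8E)-11-(furan-3-yl)-4,8-dimethylundeca-5,8-diene-1,4-diol | C/C(=C\CCc1ccoc1)C/C=C/[C@@](C)(O)CCCO | intermediate
20 | 3-[(3E,6E,8S)-4,8-dimethyl-8,11-bis(triethylsilyloxy)undeca-3,6-dien-1-yl]furan | C/C(=C\CCc1ccoc1)C/C=C/[C@@](C)(O[Si](CC)(CC)CC)CCCO[Si](CC)(CC)CC | intermediate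
21 | (4S,5E,8E)-11-(furan-3-yl)-4,8-dimethyl-4-(triethylsilyloxy)undeca-5,8-dien-1-ol | C/C(=C\CCc1ccoc1)C/C=C/[C@@](C)(O[Si](CC)(CC)CC)CCCO | intermediate
22 | (4S,5E,8E)-11-(furan-3-yl)-4,8-dimethyl-4-(triethylsilyloxy)undeca-5,8-dienal | C/C(=C\CCc1ccoc1)C/C=C/[C@@](C)(O[Si](CC)(CC)CC)CCC=O | intermediate
23 | (S)-lactic acid | C[C@H](O)C(=O)O | starting material
24 | pivalaldehyde | CC(C)(C)C=O | starting material
25 | (2S,5S)-2-tert-butyl-5-methyl-1,3-dioxolan-4-one | C[C@@H]1O[C@H](C(C)(C)C)OC1=O | intermediate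
26 | lithium (2S)-2-tert-butyl-5-methyl-1,3-dioxol-4-olate (not isolated) | CC1=C([O-])O[C@@H](C(C)(C)C)O1.[Li+] | intermediate
27 | (2S,5R)-2-tert-butyl-5-[(1R,4S,5E,8E)-11-(furan-3-yl)-1-hydroxy-4,8-dimethyl-4-(triethylsilyloxy)undeca-5,8-dien-1-yl]-5-methyl-1,3-dioxolan-4-one | C/C(=C\CCc1ccoc1)C/C=C/[C@@](C)(O[Si](CC)(CC)CC)CC[C@@H](O)[C@@]1(C)O[C@H](C(C)(C)C)OC1=O | intermediate
28 | (2S,5R)-2-tert-butyl-5-[(1R,4S,5E,8E)-1-(tert-butyldimethylsilyloxy)-11-(furan-3-yl)-4,8-dimethyl-4-(triethylsilyloxy)undeca-5,8-dien-1-yl]-5-methyl-1,3-dioxolan-4-one | C/C(=C\CCc1ccoc1)C/C=C/[C@@](C)(O[Si](CC)(CC)CC)CC[C@@H](O[Si](C)(C)C(C)(C)C)[C@@]1(C)O[C@H](C(C)(C)C)OC1=O | intermediate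
29 | (2S,3R,6S,7E,10E)-3-(tert-butyldimethylsilyloxy)-13-(furan-3-yl)-2,6,10-trimethyl-6-(triethylsilyloxy)trideca-7,10-diene-1,2-diol | C/C(=C\CCc1ccoc1)C/C=C/[C@@](C)(O[Si](CC)(CC)CC)CC[C@@H](O[Si](C)(C)C(C)(C)C)[C@@](C)(O)CO | intermediate
30 | (2R,3R,6S,7E,10E)-3-(tert-butyldimethylsilyloxy)-13-(furan-3-yl)-2-hydroxy-2,6,10-trimethyl-6-(triethylsilyloxy)trideca-7,10-dienal | C/C(=C\CCc1ccoc1)C/C=C/[C@@](C)(O[Si](CC)(CC)CC)CC[C@@H](O[Si](C)(C)C(C)(C)C)[C@@](C)(O)C=O | intermediate
31 | methyl (triphenylphosphoranylidene)acetate | COC(=O)C=P(c1ccccc1)(c1ccccc1)c1ccccc1 | starting material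
32 | methyl (2E,4S,5R,8S,9E,12E)-5-(tert-butyldimethylsilyloxy)-15-(furan-3-yl)-4-hydroxy-4,8,12-trimethyl-8-(triethylsilyloxy)pentadeca-2,9,12-trienoate | C/C(=C\CCc1ccoc1)C/C=C/[C@@](C)(O[Si](CC)(CC)CC)CC[C@@H](O[Si](C)(C)C(C)(C)C)[C@@](C)(O)/C=C/C(=O)OC | intermediate
33 | methyl (4S,5R,8S,9E,12E)-5-(tert-butyldimethylsilyloxy)-15-(furan-3-yl)-4-hydroxy-4,8,12-trimethyl-8-(triethylsilyloxy)pentadeca-9,12-dienoate (not isolated) | C/C(=C\CCc1ccoc1)C/C=C/[C@@](C)(O[Si](CC)(CC)CC)CC[C@@H](O[Si](C)(C)C(C)(C)C)[C@@](C)(O)CCC(=O)OC | intermediate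
34 | (5S)-5-[(1R,4S,5E,8E)-1-(tert-butyldimethylsilyloxy)-11-(furan-3-yl)-4,8-dimethyl-4-(triethylsilyloxy)undeca-5,8-dien-1-yl]-5-methyloxolan-2-one | C/C(=C\CCc1ccoc1)C/C=C/[C@@](C)(O[Si](CC)(CC)CC)CC[C@@H](O[Si](C)(C)C(C)(C)C)[C@]1(C)CCC(=O)O1 | intermediate
35 | (5S)-5-[(1R,4S,5E,8E)-11-(furan-3-yl)-1,4-dihydroxy-4,8-dimethylundeca-5,8-dien-1-yl]-5-methyloxolan-2-one | C/C(=C\CCc1ccoc1)C/C=C/[C@@](C)(O)CC[C@@H](O)[C@]1(C)CCC(=O)O1 | target

## Step count and risks
Total steps: 23. The longest linear sequence is 18 steps (steps 1–6, 11–15 and 17–23).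

**Step 17 (aldol).** Control at C4 is secure, but the ratio at the C5 carbinol may be modest. The fallback sets out from 22 (with 25) and comes back at 27. It fixes C5 by a reagent-controlled ketone reduction instead of during C–C bond formation.
- The aldol is run as written, and 27 is collected together with the (1S)-epimeric aldol adduct F1.
- Dess–Martin periodinane with NaHCO3 in CH2Cl2 converts both into the single C5 ketone F2, whose quaternary C4 cannot epimerise.
- Corey–Bakshi–Shibata reduction with (S)-1-methyl-3,3-diphenyltetrahydro-1H,3H-pyrrolo[1,2-c][1,3,2]oxazaborole and catecholborane (toluene, −78 → −40 °C) follows. The quaternary carbon acts as the large group and the CH2 chain as the small group, so hydride delivery gives the 5R alcohol 27.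
- Catecholborane at low temperature does not hydroborate the alkenes.

**Step 11 (copper-catalysed alkyne–allyl coupling).** The free diol may couple slowly, or some SN2′ attack may occur. The fallback sets out from 17 and comes back at 19, bypassing 18 and step 12. It forms C10–C11 as an sp2–sp3 bond.
- Hydrostannation with Bu3SnH and PdCl2(PPh3)2 (2 mol %) in THF at 0 °C is steered by the bulky tertiary carbinol to the terminal carbon. It gives the (E)-vinylstannane diol F3.
- Stille coupling of this stannane with bromide 10 uses Pd2(dba)3 (dba = dibenzylideneacetone, 2.5 mol %) and AsPh3 (10 mol %) in DMF at rt. It joins the primary allylic terminus with retention of both alkene geometries and gives 19 directly.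

**Step 22 (conjugate reduction and lactonisation).** The enoate next to a quaternary carbon may react slowly, and the silane may silylate the free alcohol. The fallback sets out from 29 and comes back at 34, bypassing steps 20–22. It avoids any alkene at C2–C3.
- TsCl in pyridine at 0 °C gives the primary tosylate F4.
- K2CO3 in MeOH closes it to the terminal epoxide F5 with the C4–O bond retained.
- NaCH(CO2Et)2 in EtOH at reflux opens the oxirane at its CH2 carbon and lactonises in the same pot, giving the α-ethoxycarbonyl lactone F6.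
- Krapcho dealkoxycarbonylation (LiCl, H2O, DMSO, 140 °C) then delivers 34.

## Further compounds
F1 | step 17 | (2S,5R)-2-tert-butyl-5-[(1S,4S,5E,8E)-11-(furan-3-yl)-1-hydroxy-4,8-dimethyl-4-(triethylsilyloxy)undeca-5,8-dien-1-yl]-5-methyl-1,3-dioxolan-4-one | C/C(=C\CCc1ccoc1)C/C=C/[C@@](C)(O[Si](CC)(CC)CC)CC[C@H](O)[C@@]1(C)O[C@H](C(C)(C)C)OC1=O
F2 | step 17 | (2S,5R)-2-tert-butyl-5-[(4S,5E,8E)-11-(furan-3-yl)-4,8-dimethyl-4-(triethylsilyloxy)undeca-5,8-dienoyl]-5-methyl-1,3-dioxolan-4-one | C/C(=C\CCc1ccoc1)C/C=C/[C@@](C)(O[Si](CC)(CC)CC)CCC(=O)[C@@]1(C)O[C@H](C(C)(C)C)OC1=O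
F3 | step 11 | (4S,5E)-4-methyl-6-(tributylstannyl)hex-5-ene-1,4-diol | CCCC[Sn](CCCC)(CCCC)/C=C/[C@@](C)(O)CCCO
F4 | step 22 | (2S,3R,6S,7E,10E)-3-(tert-butyldimethylsilyloxy)-13-(furan-3-yl)-2-hydroxy-2,6,10-trimethyl-6-(triethylsilyloxy)trideca-7,10-dien-1-yl 4-methylbenzenesulfonate | C/C(=C\CCc1ccoc1)C/C=C/[C@@](C)(O[Si](CC)(CC)CC)CC[C@@H](O[Si](C)(C)C(C)(C)C)[C@@](C)(O)COS(=O)(=O)c1ccc(C)cc1
F5 | step 22 | (2S)-2-[(1R,4S,5E,8E)-1-(tert-butyldimethylsilyloxy)-11-(furan-3-yl)-4,8-dimethyl-4-(triethylsilyloxy)undeca-5,8-dien-1-yl]-2-methyloxirane | C/C(=C\CCc1ccoc1)C/C=C/[C@@](C)(O[Si](CC)(CC)CC)CC[C@@H](O[Si](C)(C)C(C)(C)C)[C@]1(C)CO1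
F6 | step 22 | ethyl (5S)-5-[(1R,4S,5E,8E)-1-(tert-butyldimethylsilyloxy)-11-(furan-3-yl)-4,8-dimethyl-4-(triethylsilyloxy)undeca-5,8-dien-1-yl]-5-methyl-2-oxooxolane-3-carboxylate (epimers at C3) | C/C(=C\CCc1ccoc1)C/C=C/[C@@](C)(O[Si](CC)(CC)CC)CC[C@@H](O[Si](C)(C)C(C)(C)C)[C@]1(C)CC(C(=O)OCC)C(=O)O1
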